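## Structural features

Borregomycin E (14) is a flat, fully aromatic pentacycle of the 11,12-dihydroindolo[2,3-a]carbazole type. Benzene rings A and E, pyrrole rings B and D and a central benzene ring C are fused in the order A–B–C–D–E, and both pyrrole nitrogens (N12 in ring B, N11 in ring D) sit on the same edge of ring C, on the neighbouring carbons C11b and C11a. Ring C carries no hydrogen: C5 and C6 bear methoxy groups, C4b and C6a are bonded to the aryl carbons C4a and C6b, and C11a and C11b to nitrogen. Rings A and E each carry one chlorine (C2, C9), para to C4a/C6b and meta to the nitrogen-bearing C12a/C10a. There is no stereocentre, and a twofold axis through the midpoints of C5–C6 and C11a–C11b makes the two halves identical. The fragile features are ring C itself, a 1,2-diamino-4,5-dialkoxybenzene that is easily oxidised towards a quinone diimine, the two free N–H groups in the bay, and the two aryl chlorides, which must survive every transition-metal step. The real difficulty is the hexasubstituted ring C: two oxygens, two nitrogens and two aryl carbons must be placed around one benzene ring without ambiguity. The key step uses the fact that ring C is three two-carbon units (C4b–C5, C6–C6a, C11a–C11b), each already carrying its heteroatom, held together by the three-atom bridges C4a–C12a–N12 and C6b–C10a–N11, which become rings B and D.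

## Logic of the disconnections

14 ⇒ 12. The N11–S and N12–S bonds are cut. The sulfonyl groups are not part of the target, but they are what makes a nitrogen-substituted alkyne isolable, and they match the closest precedent for the ring-forming step. The forward step must cleave two crowded sulfonamides without touching C–Cl or O–CH3; the steric clash of the two groups in the bay should help.

12 ⇒ 11. C4b–C11b, C5–C6 and C6a–C11a are cut, which opens rings B, C and D at once and leaves an acyclic, symmetric triyne. The gain is the largest possible: all six substituents of ring C are already attached to sp carbons, so the arene can form in one way only. The forward step must make intramolecular trimerisation faster than oligomerisation, must tolerate two ynol ethers and a doubly nitrogen-substituted alkyne, and must leave C–Cl alone.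

11 ⇒ 7 + 10 (from 8 through 9). The two aryl–alkynyl bonds C4a–C4b and C6b–C6a are cut. Cutting here, and not earlier, is a deliberate change of order: the acid-labile ynol ethers appear only one step before they are consumed. No intermediate then holds an acidic sulfonamide N–H next to an ynol ether, a pairing that invites 5-endo closure to a 2-methoxyindole. Everything up to 7 is a robust aryl iodide. The forward step must couple at C–I twice, leave C–Cl and the N–C≡C–N unit alone, and be worked up without acid.

7 ⇒ 5 + 3 (through 6). One N–C(sp) bond is cut. Both halves come from the same sulfonamide, so the symmetry of the target is used in full. The forward step asks a sulfonamide anion to displace chloride from an sp carbon that already carries a sulfonamide nitrogen at the other end; this is the one unprecedented bond formation on the way to 11.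

5 ⇒ 3 + 4. The other N–C bond is cut. 4 supplies the two central carbons at the alkyne oxidation level for almost no cost. The forward step must stop after a single addition of nitrogen.

3 ⇒ 1 + 2. The N–S bond is cut. 1 already has chlorine para to the iodinated carbon and meta to nitrogen, which is exactly the C2/C9 pattern, so no aromatic substitution chemistry is needed.

## Other disconnections considered

Alternative 1: The cut is at C5–O and C6–O, leaving the bare chlorinated indolocarbazole A1 (2,9-dichloro-11,12-dihydroindolo[2,3-a]carbazole). In the forward sense A1 would be oxidised at a carbon anode in basic methanol, twice taking up methanol, and would arrive at the quinone diimine A2 (2,9-dichloro-5,6-dimethoxyindolo[2,3-a]carbazole without N–H).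

- In its favour: C5 and C6 are para to N11 and N12 in the most electron-rich ring, so the radical cation should be captured there. No alkyne and no protecting group is involved, and A1 is a simple symmetric compound.
- Against it here: A2 is two hydrogens short of 14, so six electrons must be passed and a closing two-electron reduction added. Carbazole radical cations also couple at carbon and at nitrogen. C3 and C8 are likewise para to nitrogen, shielded only by the neighbouring chlorines. Each methoxylated intermediate is easier to oxidise than its precursor, so over-oxidation to ketals is a standing risk.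
- Comparison: on structure the chosen plan is stronger, because connectivity fixes the substitution pattern where this plan relies on innate site selectivity. On mechanism the two are different in kind (electron transfer and cation capture against organometallic bond formation); anodic methoxylation of electron-rich arenes is an established class, so on precedent for the reaction type this alternative is at least the equal. On step economy it is the better plan, since A1 is short to make and nothing has to be protected.

Alternative 2: The cut is at C5–C6, giving the protected biindole dialdehyde A3 (di-tert-butyl 6,6'-dichloro-3,3'-diformyl-2,2'-biindole-1,1'-dicarboxylate). In the forward sense a carbene catalyst with an amine base would join the two formyl carbons in an intramolecular benzoin reaction, and the adduct would tautomerise to the aromatic catechol A4 (di-tert-butyl 2,9-dichloro-5,6-dihydroxyindolo[2,3-a]carbazole-11,12-dicarboxylate).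

- In its favour: it uses the twofold symmetry as fully as the chosen plan, which is a point of equality. The bond is made by a well-understood umpolung, aromatisation drives the tautomerisation, and every step before and after is of a known type, which makes it the better plan on precedent.
- Against it here: A3 needs the biindole core, two formylations and two carbamates before the key step. Indole-3-carbaldehydes are vinylogous formamides and poor acceptors, which the carbamates only partly correct. A4 is an air-sensitive catechol next to carbamates that can migrate to oxygen under base, and two O-methylations and a deprotection still follow.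
- Comparison: the key step closes one ring and makes one bond, against three and three in the chosen plan, and the route would be about eight or nine steps against six, so it is the weaker on step economy.

Alternative 3: The cuts are N12–C11b and C4b–C5, giving the alkynyl indole A5 (1-{2-[(2-amino-4-chlorophenyl)ethynyl]-6-chloro-1H-indol-3-yl}-2,2-dimethoxyethan-1-one). In the forward sense a cationic monovalent gold catalyst with a sulfonic acid would close ring B by 5-endo attack of the aniline on the alkyne. The new indole C3 would then attack the oxocarbenium ion from the acetal, close ring C and, after loss of methanol and enolisation, give the phenol A6 (2,9-dichloro-5-methoxy-11,12-dihydroindolo[2,3-a]carbazol-6-ol).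

- In its favour: two rings form in one flask by elementary steps that are each well known, so on precedent it is the better plan. The aminoaryl half of A5 can be taken from 1.
- Against it here: the twofold symmetry is not used. The two oxygens arrive differentiated, so a chemoselective O-methylation in the presence of two N–H groups must follow (plausible, since the phenol is far more acidic). A5 combines a free aniline, an acid-labile acetal and a ketone in one molecule and takes several steps to build. A6 is an oxidation-prone aminophenol.
- Comparison: the step count should be about equal to that of the chosen plan. On structure the chosen plan is more direct, since both methoxy groups and both halves are delivered at once. On mechanism the alternative is safer, since nothing in it goes beyond known reactivity.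

Key step: step 5

Remark on the chemistry: N,N'-disulfonyl ynediamines such as 7 and 11 are assumed to be isolable at room temperature, by analogy with N-sulfonyl ynamides. Both are nevertheless meant to be used without storage. Atom numbers follow indolo[2,3-a]carbazole nomenclature.

## Route

Step 1
Reactants: 1 5-chloro-2-iodoaniline; 2 p-toluenesulfonyl chloride
Product: 3 N-(5-chloro-2-iodophenyl)-4-methylbenzenesulfonamide
Conditions: pyridine, CH2Cl2, 0 °C → rt
Reagents that add atoms: p-toluenesulfonyl chloride 2, Cc1ccc(cc1)S(=O)(=O)Cl
Why: Sulfonylation of a primary aniline with a sulfonyl chloride and pyridine; the ortho iodine slows a second sulfonylation, so the mono-sulfonamide should be obtained cleanly.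

Step 2
Reactants: 3 N-(5-chloro-2-iodophenyl)-4-methylbenzenesulfonamide; 4 trichloroethylene
Product: 5 (E)-N-(5-chloro-2-iodophenyl)-N-(1,2-dichloroethenyl)-4-methylbenzenesulfonamide
Conditions: Cs2CO3 (1.5 equiv), DMF, 50 °C
Reagents that add atoms: trichloroethylene 4, ClC=C(Cl)Cl
Why: Carbonate dehydrochlorinates 4 to dichloroacetylene in the flask, the sulfonamide anion adds to it and anti protonation gives the E-dichloroenamide, a known entry to ynamides from N-aryl sulfonamides; C–I and C–Cl of the arene are inert to carbonate, and the electrophile is never isolated.

Step 3
Reactants: 5 (E)-N-(5-chloro-2-iodophenyl)-N-(1,2-dichloroethenyl)-4-methylbenzenesulfonamide; 3 N-(5-chloro-2-iodophenyl)-4-methylbenzenesulfonamide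
Product: 7 N,N'-(ethyne-1,2-diyl)bis[N-(5-chloro-2-iodophenyl)-4-methylbenzenesulfonamide], via chloroynamide 6 (not isolated)
Conditions: 5, KN(SiMe3)2 (1.1 equiv), THF, −78 → −40 °C; then 3 + KN(SiMe3)2 (1.2 equiv) in DMF, −40 → 50 °C
Reagents that add atoms: none
Why: Proposed new method: the silylamide base removes the vinylic hydrogen of 5 and chloride leaves, giving chloroynamide 6 (a conversion known for dichloroenamides); the potassium salt of 3 should then add to the chlorine-bearing sp carbon of 6, the less hindered carbon and the one remote from nitrogen, and the α-sulfonamido vinyl anion expels chloride to give 7, while attack at the other carbon would give an α-chloro carbenoid that can reach the same alkyne by a Fritsch–Buttenberg–Wiechell-type 1,2-shift of nitrogen; the aprotic medium and the slight excess of base return any protonated chloro-enediamide to the alkyne; the closest known reaction type is the addition of sulfonamide anions to dichloroacetylene (as in step 2) and nucleophilic substitution at the sp carbon of 1-haloalkynes, whereas a haloalkyne that already carries a sulfonamide nitrogen has not been used as the electrophile.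

Step 4
Reactants: 7 N,N'-(ethyne-1,2-diyl)bis[N-(5-chloro-2-iodophenyl)-4-methylbenzenesulfonamide]; 8 chloroacetaldehyde dimethyl acetal
Product: 11 N,N'-(ethyne-1,2-diyl)bis{N-[5-chloro-2-(methoxyethynyl)phenyl]-4-methylbenzenesulfonamide}, via lithium methoxyacetylide 9 (not isolated), via methoxyethynylzinc chloride 10 (not isolated)
Conditions: 8, LiNEt2 (3 equiv), THF, 0 °C; ZnCl2, 0 °C; then 7, Pd(PPh3)4 (5 mol%), THF, rt (3 equiv of 10); filtration through Et3N-deactivated silica
Reagents that add atoms: methoxyethynylzinc chloride 10, COC#C[Zn]Cl, made in the flask from chloroacetaldehyde dimethyl acetal 8, COC(CCl)OC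
Why: Three equivalents of lithium amide take 8 through loss of methoxide and of chloride to the lithium acetylide 9, and zinc chloride turns it into 10; Negishi coupling of alkoxyethynylzinc chlorides with aryl iodides at room temperature is a known route to aryl ynol ethers, zerovalent palladium inserts into C–I far faster than into C–Cl, N-sulfonyl N-alkynes tolerate palladium cross-coupling, and the neutral, acid-free medium preserves the ynol ethers.

Step 5
Reactants: 11 N,N'-(ethyne-1,2-diyl)bis{N-[5-chloro-2-(methoxyethynyl)phenyl]-4-methylbenzenesulfonamide}
Product: 12 2,9-dichloro-5,6-dimethoxy-11,12-bis(4-methylbenzenesulfonyl)-11,12-dihydroindolo[2,3-a]carbazole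
Conditions: RhCl(PPh3)3 (10 mol%), toluene (0.005 M, slow addition of 11), 4 Å MS, 80 °C, argon
Reagents that add atoms: none
Why: Proposed new method: monovalent rhodium, after loss of one PPh3, should bind one methoxyalkyne and the central N–C≡C–N unit of 11, which form a 1,6-diyne through C4a–C12a–N12, and couple them oxidatively to a trivalent rhodacyclopentadiene, making C4b–C11b and closing five-membered ring B. The second methoxyalkyne, held by the identical bridge C6b–C10a–N11, then inserts into the Rh–C11a bond, making C6a–C11a and closing five-membered ring D, and C–C reductive elimination from the rhodacycloheptatriene makes C5–C6, closes six-membered ring C and returns monovalent rhodium. The closest known reaction type is the RhCl(PPh3)3-catalysed [2+2+2] cycloaddition of diynes made of an N-sulfonyl ynamide and an ortho-alkynylaryl group with a third alkyne, which gives N-sulfonyl carbazoles; new here are the second sulfonamide nitrogen on the ynamide and the presence of all three alkynes in one molecule. No stereocentre is formed. Regiochemistry needs no control, because each alkyne can reach its neighbour only through a three-atom bridge, so all six substituents of ring C are placed by connectivity. The selectivity that matters is intramolecular trimerisation over oligomerisation and over hydration of the ynol ethers; high dilution with slow addition, molecular sieves and a neutral, weakly Lewis acidic catalyst should secure it, and C–Cl is inert to this complex. The strain of two sulfonyl groups on N11 and N12 is set against the large energy released when ring C becomes aromatic.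

Step 6
Reactants: 12 2,9-dichloro-5,6-dimethoxy-11,12-bis(4-methylbenzenesulfonyl)-11,12-dihydroindolo[2,3-a]carbazole
Product: 14 Borregomycin E (2,9-dichloro-5,6-dimethoxy-11,12-dihydroindolo[2,3-a]carbazole), via mono-tosyl indolocarbazole 13 (not isolated)
Conditions: Cs2CO3 (6 equiv), THF/MeOH (2:1), 65 °C, argon
Reagents that add atoms: none
Why: Cleavage of N-sulfonyl indoles and carbazoles by methoxide formed from Cs2CO3 in methanol is a known deprotection in which the carbazolide is the leaving group; relief of the bay strain should make the first cleavage (to 13) fast, aryl chlorides and aryl methyl ethers are inert, and work-up under argon protects the electron-rich product.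

## Compound list

1 | 5-chloro-2-iodoaniline | Nc1cc(Cl)ccc1I | starting material
2 | p-toluenesulfonyl chloride | Cc1ccc(cc1)S(=O)(=O)Cl | starting material
3 | N-(5-chloro-2-iodophenyl)-4-methylbenzenesulfonamide | Cc1ccc(cc1)S(=O)(=O)Nc1cc(Cl)ccc1I | intermediate
4 | trichloroethylene | ClC=C(Cl)Cl | starting material
5 | (E)-N-(5-chloro-2-iodophenyl)-N-(1,2-dichloroethenyl)-4-methylbenzenesulfonamide | Cl/C(=C/Cl)N(c1cc(Cl)ccc1I)S(=O)(=O)c1ccc(C)cc1 | intermediate
6 | N-(chloroethynyl)-N-(5-chloro-2-iodophenyl)-4-methylbenzenesulfonamide | ClC#CN(c1cc(Cl)ccc1I)S(=O)(=O)c1ccc(C)cc1 | intermediate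
7 | N,N'-(ethyne-1,2-diyl)bis[N-(5-chloro-2-iodophenyl)-4-methylbenzenesulfonamide] | Cc1ccc(cc1)S(=O)(=O)N(C#CN(c1cc(Cl)ccc1I)S(=O)(=O)c1ccc(C)cc1)c1cc(Cl)ccc1I | intermediate
8 | chloroacetaldehyde dimethyl acetal | COC(CCl)OC | starting material
9 | lithium methoxyacetylide | [Li]C#COC | intermediate
10 | methoxyethynylzinc chloride | COC#C[Zn]Cl | intermediate
11 | N,N'-(ethyne-1,2-diyl)bis{N-[5-chloro-2-(methoxyethynyl)phenyl]-4-methylbenzenesulfonamide} | COC#Cc1ccc(Cl)cc1N(C#CN(c1cc(Cl)ccc1C#COC)S(=O)(=O)c1ccc(C)cc1)S(=O)(=O)c1ccc(C)cc1 | intermediate
12 | 2,9-dichloro-5,6-dimethoxy-11,12-bis(4-methylbenzenesulfonyl)-11,12-dihydroindolo[2,3-a]carbazole | COc1c(OC)c2c3ccc(Cl)cc3n(S(=O)(=O)c3ccc(C)cc3)c2c2n(S(=O)(=O)c3ccc(C)cc3)c3cc(Cl)ccc3c12 | intermediate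
13 | 2,9-dichloro-5,6-dimethoxy-11-(4-methylbenzenesulfonyl)-11,12-dihydroindolo[2,3-a]carbazole | COc1c(OC)c2c3ccc(Cl)cc3n(S(=O)(=O)c3ccc(C)cc3)c2c2[nH]c3cc(Cl)ccc3c12 | intermediate
14 | Borregomycin E, 2,9-dichloro-5,6-dimethoxy-11,12-dihydroindolo[2,3-a]carbazole | COc1c(OC)c2c3ccc(Cl)cc3[nH]c2c2[nH]c3cc(Cl)ccc3c12 | target

## Step count and risks

Total step count: 6. Longest linear sequence: 6 steps (1 → 3 → 5 → 7 → 11 → 12 → 14).

Least certain steps, the two labelled ones first.

Step 5 (key step). What may go wrong: oligomerisation of the triyne or hydration of its ynol ether ends may outrun the second alkyne insertion, which builds the bay strain between the two sulfonyl groups. The doubly nitrogen-substituted alkyne may also break down at the metal before it is incorporated. Fallback with known reactions only, setting out from 1 and returning at 14, with no nitrogen substituent at any stage: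
- Veratrole is lithiated twice next to its oxygens (n-BuLi, TMEDA) and quenched with 2-isopropoxy-4,4,5,5-tetramethyl-1,3,2-dioxaborolane to give 2,2'-(2,3-dimethoxy-1,4-phenylene)bis(4,4,5,5-tetramethyl-1,3,2-dioxaborolane) F1.
- Double Suzuki–Miyaura coupling of F1 with 1 at its C–I bond (Pd(dppf)Cl2, K3PO4, dioxane/water, 90 °C) should give 2,2'-(2,3-dimethoxy-1,4-phenylene)bis(5-chloroaniline) F2.
- Diazotisation and azide transfer (t-BuONO, Me3SiN3, MeCN, 0 °C → rt) should give 1,4-bis(2-azido-4-chlorophenyl)-2,3-dimethoxybenzene F3.
- Thermolysis in o-dichlorobenzene at 170 °C releases two aryl nitrenes, which can only insert into the two remaining C–H bonds of the central ring; this closes rings B and D and gives 14.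

Step 3. What may go wrong: addition of the hindered, weakly nucleophilic sulfonamide anion to 6 may be slower than decomposition of 6. Protonation of the vinyl anion may halt the sequence at a chloro-enediamide, or attack at the nitrogen-bearing carbon may end in a ketene aminal instead of the alkyne. Fallback with known reactions only, setting out from 3 and returning at 12, so that step 6 is kept:
- Veratrole is lithiated twice and borylated as above to give 2,2'-(2,3-dimethoxy-1,4-phenylene)bis(4,4,5,5-tetramethyl-1,3,2-dioxaborolane) F4 (the same compound as F1).
- Double Suzuki–Miyaura coupling of F4 with 3 (Pd(dppf)Cl2, K3PO4, dioxane/water, 90 °C) should give N,N'-[(2,3-dimethoxy-1,4-phenylene)bis(5-chloro-2,1-phenylene)]bis(4-methylbenzenesulfonamide) F5.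
- Double oxidative C–H amination of the N-sulfonyl 2-aminobiaryl units (Pd(OAc)2 10 mol%, 2KHSO5·KHSO4·K2SO4, TsOH, DMF, rt → 50 °C, through divalent palladium) forms the two N–C bonds at the only free positions of the central ring and gives 12. The second closure places the sulfonyl groups side by side and is the slow point of this detour.

Step 4. What may go wrong: the N–C≡C–N unit may be lost under palladium, by aminopalladation with diethylamine carried in with the zinc reagent or by carbopalladation after oxidative addition. The second coupling may be incomplete, or the ynol ethers may be hydrated during isolation. Fallback that reverses the order of events, setting out from 3 and returning at 11, so that the N–C≡C–N unit never meets palladium: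
- 3 is deprotonated with NaH and coupled with 10 (Pd(PPh3)4, THF, rt) to give N-[5-chloro-2-(methoxyethynyl)phenyl]-4-methylbenzenesulfonamide F6. F6 is used at once, since its N–H lies next to the ynol ether.
- F6 with 4 and Cs2CO3 in DMF should give (E)-N-[5-chloro-2-(methoxyethynyl)phenyl]-N-(1,2-dichloroethenyl)-4-methylbenzenesulfonamide F7.
- KN(SiMe3)2 converts F7 into N-(chloroethynyl)-N-[5-chloro-2-(methoxyethynyl)phenyl]-4-methylbenzenesulfonamide F8, which is not isolated and is joined with the potassium salt of a second equivalent of F6 under the conditions of step 3 to give 11.

## Further compounds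

F1 | step 5 | 2,2'-(2,3-dimethoxy-1,4-phenylene)bis(4,4,5,5-tetramethyl-1,3,2-dioxaborolane) | COc1c(OC)c(B2OC(C)(C)C(C)(C)O2)ccc1B1OC(C)(C)C(C)(C)O1
F2 | step 5 | 2,2'-(2,3-dimethoxy-1,4-phenylene)bis(5-chloroaniline) | COc1c(OC)c(-c2ccc(Cl)cc2N)ccc1-c1ccc(Cl)cc1N
F3 | step 5 | 1,4-bis(2-azido-4-chlorophenyl)-2,3-dimethoxybenzene | COc1c(OC)c(-c2ccc(Cl)cc2N=[N+]=[N-])ccc1-c1ccc(Cl)cc1N=[N+]=[N-]
F4 | step 3 | 2,2'-(2,3-dimethoxy-1,4-phenylene)bis(4,4,5,5-tetramethyl-1,3,2-dioxaborolane) | COc1c(OC)c(B2OC(C)(C)C(C)(C)O2)ccc1B1OC(C)(C)C(C)(C)O1
F5 | step 3 | N,N'-[(2,3-dimethoxy-1,4-phenylene)bis(5-chloro-2,1-phenylene)]bis(4-methylbenzenesulfonamide) | COc1c(OC)c(-c2ccc(Cl)cc2NS(=O)(=O)c2ccc(C)cc2)ccc1-c1ccc(Cl)cc1NS(=O)(=O)c1ccc(C)cc1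
F6 | step 4 | N-[5-chloro-2-(methoxyethynyl)phenyl]-4-methylbenzenesulfonamide | COC#Cc1ccc(Cl)cc1NS(=O)(=O)c1ccc(C)cc1
F7 | step 4 | (E)-N-[5-chloro-2-(methoxyethynyl)phenyl]-N-(1,2-dichloroethenyl)-4-methylbenzenesulfonamide | Cl/C(=C/Cl)N(c1cc(Cl)ccc1C#COC)S(=O)(=O)c1ccc(C)cc1
F8 | step 4 | N-(chloroethynyl)-N-[5-chloro-2-(methoxyethynyl)phenyl]-4-methylbenzenesulfonamide | COC#Cc1ccc(Cl)cc1N(C#CCl)S(=O)(=O)c1ccc(C)cc1
A1 | alternative 1 | 2,9-dichloro-11,12-dihydroindolo[2,3-a]carbazole | c1cc2c3ccc(Cl)cc3[nH]c2c2[nH]c3cc(Cl)ccc3c12
A2 | alternative 1 | 2,9-dichloro-5,6-dimethoxyindolo[2,3-a]carbazole, quinone diimine form | COC1=C2c3ccc(Cl)cc3N=C2C2=Nc3cc(Cl)ccc3C2=C1OC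
A3 | alternative 2 | di-tert-butyl 6,6'-dichloro-3,3'-diformyl-2,2'-biindole-1,1'-dicarboxylate | CC(C)(C)OC(=O)n1c(-c2c(C=O)c3ccc(Cl)cc3n2C(=O)OC(C)(C)C)c(C=O)c2ccc(Cl)cc21
A4 | alternative 2 | di-tert-butyl 2,9-dichloro-5,6-dihydroxyindolo[2,3-a]carbazole-11,12-dicarboxylate | CC(C)(C)OC(=O)n1c2cc(Cl)ccc2c2c(O)c(O)c3c4ccc(Cl)cc4n(C(=O)OC(C)(C)C)c3c21
A5 | alternative 3 | 1-{2-[(2-amino-4-chlorophenyl)ethynyl]-6-chloro-1H-indol-3-yl}-2,2-dimethoxyethan-1-one | COC(OC)C(=O)c1c(C#Cc2ccc(Cl)cc2N)[nH]c2cc(Cl)ccc12
A6 | alternative 3 | 2,9-dichloro-5-methoxy-11,12-dihydroindolo[2,3-a]carbazol-6-ol | COc1c(O)c2c3ccc(Cl)cc3[nH]c2c2[nH]c3cc(Cl)ccc3c12
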